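(Readings and results come from a simulation on assumed constants; scatter was added.)

**The exposure.** The product of partner charge and time is what the substrate feels. If you treat partner as constant at its charge (the pseudo-first-order picture), the fraction of substrate left is exp(−θ), and θ grows in proportion to that product.

| flask | substrate | partner | remark | time |
|---|---|---|---|---|
| Friday's | 0.10 M | 0.10 M | run made earlier |  |
| Tuesday's | 0.10 M | 0.40 M | run made earlier |  |
| flask | 0.10 M | 0.200 M |  | 2.5 d |

| run | time / d | substrate / % | first product / % |
|---|---|---|---|
| Friday's | 0.208 | 98 | 3 |
| Friday's | 0.625 | 94 | 2 |
| Friday's | 1.25 | 89 | 11 |
| Friday's | 1.67 | 86 | 14 |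
| Friday's | 2.50 | 83 | 14 |
| Tuesday's | 0.208 | 94 | 7 |
| Tuesday's | 0.625 | 81 | 19 |
| Tuesday's | 1.25 | 67 | 26 |
| Tuesday's | 1.67 | 57 | 28 |
| Tuesday's | 2.50 | 47 | 30 |

(readings scatter by 1.5 percentage points)

- amounts and yields of by-product count crystals too
- given per volume of solution although it is solid: crystals
- on the list of suspects stand: substrate + partner -> first product + by-product; partner + first product -> double product + by-product; partner + double product -> tris adduct + by-product; crystals <-> by-product

- how much substrate there is at 2.5 d, in percent of the substrate charged
- how much first product there is at 2.5 d, in percent of the substrate charged
- how much double product there is at 2.5 d, in percent of the substrate charged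
- how much tris adduct there is at 2.5 d, in percent of the substrate charged

**Reading it.** Tuesday's last reading gives θ = 0.755. The flask's product of charge and time is half of Tuesday's, so its exposure, the dimensionless number I carry forward, is θ = 0.378. I therefore expect 68.6% of the substrate charged to be left.

**Testing it.** Friday's product is a quarter of Tuesday's, which gives θ = 0.189 and 82.8% of the substrate left, and the reading there is 83%. So one number serves for the substrate, but it doesn't say how the reacted part divides.

**The gap.** On Tuesday, substrate lost but not found as first product was 23.0% of the charge by the last readings. A gap needing two steps in a row grows roughly as θ squared, so the flask's gap is about a quarter of that, 5.75%, leaving 25.7% as first product. The readings cannot divide the gap between double product and tris adduct.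

**The forecast.** It gives 68%, 24.5%, 6.7% and 0.8%, a larger gap than mine, and says of its last figure: “The tris step was never measured”.

**The flask.** After 2.5 d the flask holds 67.3% of substrate, 23.6% of first product, 8.37% of double product and 0.697% of tris adduct.

    substrate + partner → first product + by-product (k = 0.0370 /M/h)
    partner + first product → double product + by-product (k = 0.0600 /M/h)
    partner + double product → tris adduct + by-product (k = 0.0210 /M/h)
    crystals ⇌ by-product, rate k4*(cs4 - [by-product]) while solid is left; crystals form when [by-product] > cs4 (solubility = 31.0 mM, k = 0.270 /h)

The gap in the flask is 9.07% of the charge, against my 5.75%, and at 1.05 d first product was still made 3.65 times as fast as it was used up. The exposure 0.378 put substrate 1.3 percentage points too high. A second flask, with 0.80 M of partner for the same time, has θ = 1.51, which gives 22.1% of its substrate left, and it holds 20.5%.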